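**Strategy**

- Locants are those of the tetralone: C1 ketone, C2 and C3 methyl-bearing, C4 aryl-bearing, ring A = C4a–C8a (OMe on C6, OH on C7), ring B = the carbocycle C1–C4/C4a/C8a.
- Cuts, in retrosynthetic order: O7–Si; C4–C4a (ring B, Friedel–Crafts); C1–C8a (aryllithium on a γ-lactone); C3–C4 and the lactone O–C1 bond (crotylation of veratraldehyde, lactonisation).
- Forward: the C1–C2–C3 unit (an allylic bromide from acetaldehyde and ethyl acrylate) is joined to veratraldehyde at C3–C4 with closure of a temporary γ-lactone; the ring A aryllithium opens the lactone at C1; ring B is closed last at C4–C4a. Both arenes are bought.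
- Enabling feature: C4 is benzylic to the 3,4-dimethoxyphenyl ring and ionises readily; C4a lies para to the C7 oxygen, so ring A is nucleophilic exactly there even with the C1 acyl group ortho to it; C2 sits next to the C1 ketone and can be equilibrated.
- Stereochemistry: C3 comes from the chiral chromium catalyst; C4 is relayed from C3 in the ring closure (3,4-trans); C2 is set by thermodynamic equilibration (2,3-trans).

Key step: step 7

Assumption: the chromium 2-(ethoxycarbonyl)crotylation is taken to be syn-selective (β,γ-cis lactone), as is usual for 2-alkoxycarbonyl crotyl-metal reagents that keep the (Z) geometry. Because C4 is ionised in step 7, an anti outcome would only change which ligand antipode is used.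

**Route**

Step 1
Reactants: 1 acetaldehyde; 2 ethyl acrylate
Product: 3 ethyl 3-hydroxy-2-methylenebutanoate (racemic)
Conditions: DABCO (15 mol %), neat, sealed flask, rt
Reagents that add atoms: none
Why: Morita–Baylis–Hillman reaction: DABCO adds to the acrylate, the zwitterionic enolate adds to the reactive aldehyde and loss of the amine gives the allylic alcohol, whose stereocentre is erased in step 2.

Step 2
Reactants: 3 ethyl 3-hydroxy-2-methylenebutanoate
Product: 4 ethyl (Z)-2-(bromomethyl)but-2-enoate
Conditions: 48% aq. HBr, conc. H2SO4, 0 °C to rt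
Reagents that add atoms: hydrogen bromide, Br
Why: Acid-mediated allylic transposition (SN2′/SN1′ bromination of a Baylis–Hillman alcohol) should deliver the conjugated primary bromide as the thermodynamically preferred (Z) isomer, with the methyl group trans to the ester.

Step 3
Reactants: 4 ethyl (Z)-2-(bromomethyl)but-2-enoate; 5 3,4-dimethoxybenzaldehyde (veratraldehyde)
Product: 8 (4R,5S)-5-(3,4-dimethoxyphenyl)-4-methyl-3-methylenedihydrofuran-2(3H)-one, via silyl ether 6 (not isolated), via hydroxy ester 7 (not isolated)
Conditions: CrCl2 (10 mol %, divalent chromium), chiral carbazole-1,8-bis(oxazoline) ligand (12 mol %, antipode chosen for the 4S carbinol), Mn powder, Me3SiCl, THF, 0 °C to rt; then aq. HCl, THF, rt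
Reagents that add atoms: none
Why: Catalytic asymmetric Nozaki–Hiyama–Kishi 2-(alkoxycarbonyl)allylation: divalent chromium (regenerated by Mn, the trivalent chromium alkoxide being released by Me3SiCl as silyl ether 6) turns 4 into an allylchromium species that adds to 5 at its γ-carbon through a chair transition state in which the ligand selects the aldehyde face (4S carbinol) and the retained (Z) geometry places the methyl group syn, which sets the β-carbon (3R in 7, C3 of the target); acid then cleaves the silyl ether and 7 lactonises to the β,γ-cis lactone, from which any anti diastereomer (antipodal at the β-carbon) is removed by chromatography or crystallisation.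

Step 4
Reactants: 8 (4R,5S)-5-(3,4-dimethoxyphenyl)-4-methyl-3-methylenedihydrofuran-2(3H)-one
Product: 9 (3S,4R,5S)-5-(3,4-dimethoxyphenyl)-3,4-dimethyldihydrofuran-2(3H)-one (all-cis)
Conditions: H2 (1 atm), RhCl(PPh3)3 (5 mol %), toluene–EtOH, rt
Reagents that add atoms: none
Why: Homogeneous hydrogenation with RhCl(PPh3)3 reduces the 1,1-disubstituted conjugated alkene and leaves the benzylic C–O bond intact, hydrogen arriving anti to the cis methyl and aryl groups to give the all-cis lactone (new α-centre 3S, which becomes C2 of the target and is re-equilibrated in step 7, so either epimer would serve).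

Step 5
Reactants: 10 5-bromo-2-methoxyphenol
Product: 11 (5-bromo-2-methoxyphenoxy)triisopropylsilane
Conditions: i-Pr3SiCl, imidazole, DMF, rt
Reagents that add atoms: chlorotriisopropylsilane, CC(C)[Si](Cl)(C(C)C)C(C)C
Why: Imidazole-promoted silylation of the phenol; the bulky silyl ether tolerates aryllithium chemistry and later shields the ring A position next to it.

Step 6
Reactants: 11 (5-bromo-2-methoxyphenoxy)triisopropylsilane; 9 (3S,4R,5S)-5-(3,4-dimethoxyphenyl)-3,4-dimethyldihydrofuran-2(3H)-one
Product: 14 (2S,3R,4S)-4-(3,4-dimethoxyphenyl)-4-hydroxy-1-[4-methoxy-3-(triisopropylsilyloxy)phenyl]-2,3-dimethylbutan-1-one, via aryllithium 12 (not isolated), via lithium lactolate 13 (not isolated)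
Conditions: 11, n-BuLi, THF, −78 °C; then 9, −78 °C; AcOH quench at −78 °C
Reagents that add atoms: none
Why: Bromine–lithium exchange gives aryllithium 12, which adds once to the γ-lactone because the tetrahedral lithium lactolate 13 persists at −78 °C until the quench, so the C1–C8a bond is made without over-addition; the carbinol and C2 centres of the product (which equilibrates with its cyclic lactol) are not critical because both are reset in step 7.

Step 7
Reactants: 14 (2S,3R,4S)-4-(3,4-dimethoxyphenyl)-4-hydroxy-1-[4-methoxy-3-(triisopropylsilyloxy)phenyl]-2,3-dimethylbutan-1-one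
Product: 16 (2R,3S,4R)-4-(3,4-dimethoxyphenyl)-6-methoxy-2,3-dimethyl-7-(triisopropylsilyloxy)-3,4-dihydronaphthalen-1(2H)-one, via C2-epimeric tetralone 15 (not isolated)
Conditions: TfOH (20 mol %), (CF3)2CHOH (0.01 M), 0 °C to rt, argon; Et3N, evaporate; DBU (0.5 equiv), toluene, 60 °C
Reagents that add atoms: none
Why: Catalytic TfOH in the ionising, non-nucleophilic solvent heterolyses the C4–O bond of 14 (or of its lactol and dihydrofuran forms, which reopen under the same conditions) to a 3,4-dimethoxybenzyl cation, ring A attacks it through the carbon para to its silyloxy group (the future C4a) and proton loss restores the arene, i.e. an intramolecular Friedel–Crafts alkylation whose closest known relatives are the acid-mediated cyclodehydrations of 4-aryl-4-hydroxybutyl arenes to trans-1-aryl-2-methyltetralins. Ring B, the six-membered carbocycle, closes 6-endo with respect to the C4a=C8a π bond of ring A, while the cationic carbon is attacked exo (its aryl group stays outside the new ring). C4 (R) is the only new stereocentre and is controlled by C3: the cation adopts the conformer with the C3–H bond in its plane (least 1,3-allylic strain) and the C1–C2 tether delivers ring A to the face that leaves the aryl group and the C3 methyl group trans and pseudo-equatorial in a chair-like transition state, so the carbinol configuration of 14 does not matter. C2, which arrives as in 15 or scrambled if the dihydrofuran intervenes, is then equilibrated through the enolate (DBU) to the 2,3-trans isomer (2R), in which all three substituents are pseudo-equatorial. The step needs para rather than ortho attack on ring A (the bulky silyloxy group shields C8, and ortho attack would build a 1,2,3,4-tetrasubstituted arene), C–C closure rather than O-trapping by the ketone (the latter is reversible, the former is not) and closure faster than E1 loss of the C3 proton, which the cold, dilute, non-basic medium and the para oxygen donor of ring A favour.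

Step 8
Reactants: 16 (2R,3S,4R)-4-(3,4-dimethoxyphenyl)-6-methoxy-2,3-dimethyl-7-(triisopropylsilyloxy)-3,4-dihydronaphthalen-1(2H)-one
Product: 17 epischisandrone, (2R,3S,4R)-4-(3,4-dimethoxyphenyl)-7-hydroxy-6-methoxy-2,3-dimethyl-3,4-dihydronaphthalen-1(2H)-one
Conditions: Bu4NF, AcOH, THF, 0 °C
Reagents that add atoms: none
Why: Fluoride-mediated cleavage of the aryl silyl ether (strong Si–F bond), buffered with AcOH so that the phenoxide is protonated at once and the C2 centre next to the ketone is not disturbed.

**Compound list**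

1 | acetaldehyde | CC=O | starting material
2 | ethyl acrylate | C=CC(=O)OCC | starting material
3 | ethyl 3-hydroxy-2-methylenebutanoate (racemic) | CC(O)C(=C)C(=O)OCC | intermediate
4 | ethyl (Z)-2-(bromomethyl)but-2-enoate | C/C=C(\CBr)C(=O)OCC | intermediate
5 | 3,4-dimethoxybenzaldehyde (veratraldehyde) | COc1ccc(C=O)cc1OC | starting material
6 | ethyl (3R,4S)-4-(3,4-dimethoxyphenyl)-3-methyl-2-methylene-4-(trimethylsilyloxy)butanoate | CCOC(=O)C(=C)[C@@H](C)[C@H](O[Si](C)(C)C)c1ccc(OC)c(OC)c1 | intermediate (not isolated)
7 | ethyl (3R,4S)-4-(3,4-dimethoxyphenyl)-4-hydroxy-3-methyl-2-methylenebutanoate | CCOC(=O)C(=C)[C@@H](C)[C@H](O)c1ccc(OC)c(OC)c1 | intermediate (not isolated)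
8 | (4R,5S)-5-(3,4-dimethoxyphenyl)-4-methyl-3-methylenedihydrofuran-2(3H)-one (β,γ-cis) | O=C1C(=C)[C@@H](C)[C@@H](c2ccc(OC)c(OC)c2)O1 | intermediate
9 | (3S,4R,5S)-5-(3,4-dimethoxyphenyl)-3,4-dimethyldihydrofuran-2(3H)-one (all-cis) | O=C1[C@@H](C)[C@@H](C)[C@@H](c2ccc(OC)c(OC)c2)O1 | intermediate
10 | 5-bromo-2-methoxyphenol | COc1ccc(Br)cc1O | starting material
11 | (5-bromo-2-methoxyphenoxy)triisopropylsilane | COc1ccc(Br)cc1O[Si](C(C)C)(C(C)C)C(C)C | intermediate
12 | [4-methoxy-3-(triisopropylsilyloxy)phenyl]lithium | COc1ccc([Li])cc1O[Si](C(C)C)(C(C)C)C(C)C | intermediate (not isolated)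
13 | lithium (3S,4R,5S)-5-(3,4-dimethoxyphenyl)-2-[4-methoxy-3-(triisopropylsilyloxy)phenyl]-3,4-dimethyltetrahydrofuran-2-olate | [Li]OC1(c2ccc(OC)c(O[Si](C(C)C)(C(C)C)C(C)C)c2)[C@@H](C)[C@@H](C)[C@@H](c2ccc(OC)c(OC)c2)O1 | intermediate (not isolated)
14 | (2S,3R,4S)-4-(3,4-dimethoxyphenyl)-4-hydroxy-1-[4-methoxy-3-(triisopropylsilyloxy)phenyl]-2,3-dimethylbutan-1-one | COc1ccc(cc1O[Si](C(C)C)(C(C)C)C(C)C)C(=O)[C@@H](C)[C@@H](C)[C@H](O)c1ccc(OC)c(OC)c1 | intermediate
15 | (2S,3S,4R)-4-(3,4-dimethoxyphenyl)-6-methoxy-2,3-dimethyl-7-(triisopropylsilyloxy)-3,4-dihydronaphthalen-1(2H)-one (C2 epimer of 16) | COc1cc2c(cc1O[Si](C(C)C)(C(C)C)C(C)C)C(=O)[C@@H](C)[C@@H](C)[C@@H]2c1ccc(OC)c(OC)c1 | intermediate (not isolated)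
16 | (2R,3S,4R)-4-(3,4-dimethoxyphenyl)-6-methoxy-2,3-dimethyl-7-(triisopropylsilyloxy)-3,4-dihydronaphthalen-1(2H)-one | COc1cc2c(cc1O[Si](C(C)C)(C(C)C)C(C)C)C(=O)[C@H](C)[C@@H](C)[C@@H]2c1ccc(OC)c(OC)c1 | intermediate
17 | epischisandrone, (2R,3S,4R)-4-(3,4-dimethoxyphenyl)-7-hydroxy-6-methoxy-2,3-dimethyl-3,4-dihydronaphthalen-1(2H)-one | COc1cc2c(cc1O)C(=O)[C@H](C)[C@@H](C)[C@@H]2c1ccc(OC)c(OC)c1 | target

**Step count**

Total: 8 steps. Longest linear sequence: 7 steps (steps 1, 2, 3, 4, 6, 7, 8); step 5 is a one-step branch.

**Steps most likely to fail**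

Step 7. Process at risk: the acyl-deactivated ring A may trap the C4 cation too slowly, so that loss of the C3 proton (styrene formation, erosion of C3) or diversion into the dihydrofuran manifold wins. Fallback (sets out from allylic bromide 4, returns at tetralone 15): the two arenes exchange roles, the C4–aryl bond is made intermolecularly and ring B is closed at C1–C8a by a Parham cyclisation. Commercial 2-bromo-4-hydroxy-5-methoxybenzaldehyde is silylated (i-Pr3SiCl, imidazole) to 2-bromo-5-methoxy-4-(triisopropylsilyloxy)benzaldehyde F1. The crotylation conditions of step 3, applied to 4 and F1, should give the cis α-methylene lactone F4 through the trimethylsilyl ether F2 and the hydroxy ester F3 (neither isolated). Hydrogenation as in step 4 then gives the all-cis lactone F5. TfOH in (CF3)2CHOH ionises the benzylic C–O bond of F5 and the cation alkylates 1,2-dimethoxybenzene (in excess) at its 4-position to give the diaryl acid F6. In this intermolecular Friedel–Crafts alkylation the arene should approach the 1,3-allylic-strain-minimised cation anti to the branched C2 side chain, which, with the roles of the rings exchanged, corresponds to the 3,4-trans relationship of the target. n-BuLi (2.2 equiv, THF, −78 °C) deprotonates the acid and exchanges the bromine to give the lithiated carboxylate F7, which closes onto its own carboxylate and gives 15 on work-up. The DBU treatment of step 7 then converts 15 into 16.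

Step 3. Process at risk: insufficient syn/anti selectivity in the crotylation. Since the ligand fixes the carbinol, the minor diastereomer carries the antipodal C3 and lowers the enantiomeric purity of everything downstream if it is not removed. Fallback (sets out from lactone 8 taken together with its β-epimer, returns at lactone 9): C3 is relayed from the catalyst-set carbinol by hydrogenation instead of by the crotylation. RhCl3·3H2O in hot EtOH moves the exocyclic double bond into the ring and converts both diastereomers into the same butenolide, (R)-5-(3,4-dimethoxyphenyl)-3,4-dimethylfuran-2(5H)-one F8, in which the β-carbon is planar. Hydrogenation over Rh/Al2O3 (H2, EtOAc, rt) should then add both hydrogen atoms anti to the aryl group and give the all-cis lactone 9.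

Step 6. Process at risk: premature collapse of the lactolate (double addition of the aryllithium) or enolisation of the lactone by the aryllithium. Fallback (sets out from lactone 9, returns at hydroxy ketone 14): Me(MeO)NH·HCl and Me3Al (CH2Cl2, 0 °C to rt) open 9 to the hydroxy Weinreb amide F9. Me3SiCl and imidazole cap the alcohol as the trimethylsilyl ether F10 so that it cannot relactonise. Aryllithium 12 adds once to give the chelated tetrahedral adduct F11, and work-up with aqueous citric acid releases the ketone and removes the trimethylsilyl group to give 14.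

**Further compounds**

F1 | step 7 | 2-bromo-5-methoxy-4-(triisopropylsilyloxy)benzaldehyde | COc1cc(C=O)c(Br)cc1O[Si](C(C)C)(C(C)C)C(C)C
F2 | step 7 | ethyl (3R,4S)-4-[2-bromo-5-methoxy-4-(triisopropylsilyloxy)phenyl]-3-methyl-2-methylene-4-(trimethylsilyloxy)butanoate | CCOC(=O)C(=C)[C@@H](C)[C@H](O[Si](C)(C)C)c1cc(OC)c(O[Si](C(C)C)(C(C)C)C(C)C)cc1Br
F3 | step 7 | ethyl (3R,4S)-4-[2-bromo-5-methoxy-4-(triisopropylsilyloxy)phenyl]-4-hydroxy-3-methyl-2-methylenebutanoate | CCOC(=O)C(=C)[C@@H](C)[C@H](O)c1cc(OC)c(O[Si](C(C)C)(C(C)C)C(C)C)cc1Br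
F4 | step 7 | (4R,5S)-5-[2-bromo-5-methoxy-4-(triisopropylsilyloxy)phenyl]-4-methyl-3-methylenedihydrofuran-2(3H)-one | O=C1C(=C)[C@@H](C)[C@@H](c2cc(OC)c(O[Si](C(C)C)(C(C)C)C(C)C)cc2Br)O1
F5 | step 7 | (3S,4R,5S)-5-[2-bromo-5-methoxy-4-(triisopropylsilyloxy)phenyl]-3,4-dimethyldihydrofuran-2(3H)-one | O=C1[C@@H](C)[C@@H](C)[C@@H](c2cc(OC)c(O[Si](C(C)C)(C(C)C)C(C)C)cc2Br)O1
F6 | step 7 | (2S,3S,4R)-4-[2-bromo-5-methoxy-4-(triisopropylsilyloxy)phenyl]-4-(3,4-dimethoxyphenyl)-2,3-dimethylbutanoic acid | OC(=O)[C@@H](C)[C@@H](C)[C@@H](c1cc(OC)c(O[Si](C(C)C)(C(C)C)C(C)C)cc1Br)c1ccc(OC)c(OC)c1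
F7 | step 7 | lithium (2S,3S,4R)-4-(3,4-dimethoxyphenyl)-4-[2-lithio-5-methoxy-4-(triisopropylsilyloxy)phenyl]-2,3-dimethylbutanoate | [Li]OC(=O)[C@@H](C)[C@@H](C)[C@@H](c1cc(OC)c(O[Si](C(C)C)(C(C)C)C(C)C)cc1[Li])c1ccc(OC)c(OC)c1
F8 | step 3 | (R)-5-(3,4-dimethoxyphenyl)-3,4-dimethylfuran-2(5H)-one | O=C1C(C)=C(C)[C@@H](c2ccc(OC)c(OC)c2)O1
F9 | step 6 | (2S,3R,4S)-4-(3,4-dimethoxyphenyl)-4-hydroxy-N-methoxy-N,2,3-trimethylbutanamide | CON(C)C(=O)[C@@H](C)[C@@H](C)[C@H](O)c1ccc(OC)c(OC)c1
F10 | step 6 | (2S,3R,4S)-4-(3,4-dimethoxyphenyl)-N-methoxy-N,2,3-trimethyl-4-(trimethylsilyloxy)butanamide | CON(C)C(=O)[C@@H](C)[C@@H](C)[C@H](O[Si](C)(C)C)c1ccc(OC)c(OC)c1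
F11 | step 6 | lithium (2S,3R,4S)-4-(3,4-dimethoxyphenyl)-1-[methoxy(methyl)amino]-1-[4-methoxy-3-(triisopropylsilyloxy)phenyl]-2,3-dimethyl-4-(trimethylsilyloxy)butan-1-olate | [Li]OC(c1ccc(OC)c(O[Si](C(C)C)(C(C)C)C(C)C)c1)(N(C)OC)[C@@H](C)[C@@H](C)[C@H](O[Si](C)(C)C)c1ccc(OC)c(OC)c1
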